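**Retrosynthetic overview**
1. Target: (13E)-labda-7,13-diene-15,17-diyl diacetate (5S,9R,10S; labdane numbers used throughout). Enabling feature: ring A (C1–C2–C3–C4–C5–C10) carries no functional group and shares only the C5–C10 bond with ring B, next to the C9 stereocentre. It can therefore be cut into a diene C2=C3–C4=C5 and the alkene C1=C10(CH3), which is an isopropenyl group on C9, with C6–C7–C8–C9 of ring B as the tether.
2. Key disconnection: C1–C2 and C5–C10 by an intramolecular Diels–Alder reaction of the acyclic tetraene 10. Rings A and B form together in that step; no carbocycle exists before it.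
3. Temporary groups: a C3 silyl enol ether (it allows the second C4 methyl to be added by enolate methylation; C3=O is then removed by Wolff–Kishner reduction) and a C7 oxygen (later moved to C17 by 1,3-transposition, which also creates C7=C8).
4. Precursor 10 from (S)-limonene: ring cleavage gives C9 with its isopropenyl group, the CH2CH2COCH3 arm (C11–C13, C16) and a CH2CHO arm (C8, C7); α-methylenation adds C17; a vinylogous Mukaiyama aldol adds C6–C2.
5. End game: Horner–Wadsworth–Emmons olefination (C14, C15), transposition, ester reduction, acetylation.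

Key step: step 8

Remark: C7 is a temporary stereocentre that does not reach the target; the 7β configuration is assumed and drawn, reached with the appropriate antipode of the catalyst in step 4, and the 7α epimer would follow the same steps.

**Step 1**
Reactants: 1 (S)-(−)-limonene
Product: 2 (3S)-6-oxo-3-(prop-1-en-2-yl)heptanal
Conditions: O3 (1 equiv), CH2Cl2–MeOH, −78 °C; then Me2S, −78 °C → rt
Reagents that add atoms: ozone, [O-][O+]=O
Why: Chemoselective ozonolysis: the electron-rich trisubstituted ring alkene reacts with ozone far faster than the 1,1-disubstituted isopropenyl group, so one equivalent of ozone and a reductive work-up should open only the ring and leave the stereocentre (the later C9) untouched.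

**Step 2**
Reactants: 2 (3S)-6-oxo-3-(prop-1-en-2-yl)heptanal
Product: 3 (3R)-2-methylidene-6-oxo-3-(prop-1-en-2-yl)heptanal
Conditions: 37% aq. CH2O, pyrrolidine (10 mol %), EtCO2H (10 mol %), i-PrOH, 45 °C
Reagents that add atoms: formaldehyde, C=O
Why: Amine-catalysed Mannich condensation and elimination (α-methylenation of an aldehyde) runs through the enamine of the aldehyde only, so the methyl ketone is spared and the β-stereocentre, which is not part of the enamine, keeps its configuration (the descriptor changes only through the priority rules); the new CH2 is C17.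

**Step 3**
Reactants: 4 methyl tiglate
Product: 5 tert-butyl[(1-methoxy-2-methylbuta-1,3-dien-1-yl)oxy]dimethylsilane
Conditions: LiN(i-Pr)2, THF–DMPU, −78 °C; TBSCl, −78 → 0 °C
Reagents that add atoms: tert-butyldimethylsilyl chloride, CC(C)(C)[Si](C)(C)Cl
Why: γ-Deprotonation of the enoate by the amide base in the presence of DMPU gives the extended lithium dienolate, which is trapped on oxygen by the silyl chloride (silyl ketene acetal formation; the acetal double-bond geometry is irrelevant for step 4).

**Step 4**
Reactants: 3 (3R)-2-methylidene-6-oxo-3-(prop-1-en-2-yl)heptanal; 5 silyl ketene acetal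
Product: 6 methyl (2E,5S,7R)-5-hydroxy-2-methyl-6-methylidene-10-oxo-7-(prop-1-en-2-yl)undec-2-enoate
Conditions: 4-(1H-indol-3-ylmethyl)-2-phenyl-3-tosyl-1,3,2-oxazaborolidin-5-one (from N-tosyltryptophan and PhBCl2; the enantiomer that gives 5S), i-PrOH, EtCN, −78 °C
Reagents that add atoms: none
Why: Vinylogous Mukaiyama aldol reaction: the boron Lewis acid binds the aldehyde of 3 in preference to its ketone, the α-methyl group of 5 steers attack to the γ-carbon (C6) and leads to the 2E enoate, and the chiral oxazaborolidinone fixes C7 by catalyst control (5S in 6), a centre that only keeps 6–17 single diastereomers because it is erased in step 12.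

**Step 5**
Reactants: 6 hydroxy keto ester
Product: 7 methyl (2E,5S,7R)-5-hydroxy-2-methyl-6-methylidene-9-(2-methyl-1,3-dioxolan-2-yl)-7-(prop-1-en-2-yl)non-2-enoate
Conditions: HOCH2CH2OH, pyridinium p-toluenesulfonate (cat.), benzene, reflux, Dean–Stark trap
Reagents that add atoms: ethane-1,2-diol, OCCO
Why: Acid-catalysed ketalisation with azeotropic removal of water masks the only ketone as a dioxolane, so that the organometallic, enolate and hydrazine steps ahead cannot touch C13; the conjugated ester and the allylic alcohol are inert to the weak acid.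

**Step 6**
Reactants: 7 hydroxy ester ketal
Product: 9 (3E,6S,8R)-6-hydroxy-3-methyl-7-methylidene-10-(2-methyl-1,3-dioxolan-2-yl)-8-(prop-1-en-2-yl)dec-3-en-2-one, via Weinreb amide 8 (not isolated)
Conditions: MeNH(OMe)·HCl, i-PrMgCl, THF, −20 °C; then MeMgBr, −20 → 0 °C; aq. NH4Cl
Reagents that add atoms: methylmagnesium bromide, C[Mg]Br; N,O-dimethylhydroxylamine hydrochloride, CNOC.Cl (its atoms are carried only in 8)
Why: One-pot conversion of an ester into a ketone through a Weinreb amide: the magnesium amide of N,O-dimethylhydroxylamine opens the ester, and the chelated tetrahedral adduct of 8 with MeMgBr survives until work-up, so the methyl ketone forms without over-addition while the C7 alkoxide stays a spectator.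

**Step 7**
Reactants: 9 hydroxy enone
Product: 10 (3E,6S,8R)-2,6-bis(tert-butyldimethylsilyloxy)-3-methyl-7-methylidene-10-(2-methyl-1,3-dioxolan-2-yl)-8-(prop-1-en-2-yl)deca-1,3-diene
Conditions: TBSOTf (2.5 equiv), Et3N, CH2Cl2, −78 → 0 °C
Reagents that add atoms: tert-butyldimethylsilyl trifluoromethanesulfonate, CC(C)(C)[Si](C)(C)OS(=O)(=O)C(F)(F)F
Why: Soft enolisation with a silyl triflate and an amine removes a proton from the α′-methyl group of the enone to give the cross-conjugated 2-siloxydiene with the 3E geometry intact (silyl dienol ether formation) and silylates the C7 hydroxyl in the same operation.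

**Step 8**
Reactants: 10 acyclic siloxydiene tetraene
Product: 11 3,7β-bis(tert-butyldimethylsilyloxy)-13,13-(ethylenedioxy)-14,15,18-trinorlabda-3,8(17)-diene (trans-fused; 5α-H 9α-H 10β-CH3)
Conditions: toluene (0.01 M), BHT, Et3N (trace), sealed tube, 190–200 °C
Reagents that add atoms: none
Why: A thermal, concerted but asynchronous suprafacial [4π+2π] cycloaddition joins the 2-siloxy-3-methylbutadiene C2=C3(OTBS)–C4(CH3)=C5 (held largely s-cis by its two inner substituents) to the unactivated 1,1-disubstituted alkene C1=C10, forming C1–C2 and C5–C10 in one event. The closest known reaction type is the type 1 intramolecular Diels–Alder reaction of 1,7,9-decatrienes that carry an isopropenyl dienophile, used to make angularly methylated octalins at 180–220 °C. Ring A closes as the new cyclohexene itself (the enol ether double bond is left at C3=C4), and ring B closes through the same C5–C10 bond across the four-carbon tether C6–C9 in the fused mode; the bridged regiochemistry and any reaction of the C8=C17 alkene are excluded by tether length. C10 and C5 are set by the limonene-derived C9: in the chair-like tether the C9 side chain (and the C7 silyloxy group) sits equatorial, so the diene adds to the face of C1=C10 that bears the C9 hydrogen and the side chain ends up anti to the new C5–C10 bond (9α-H and 10β-CH3 as in the target). The step needs the tether-exo (methyl-endo) transition state that gives the trans ring fusion (5α-H); it should be preferred because the tether-endo alternative must fold the branched C9 and the sp2 C8 under the diene against the C4 methyl group, whereas only the small C10 methyl lies there in the trans mode, and the sp2 C8 spares that methyl one 1,3-diaxial contact. The E geometry of C4=C5 (from step 4) places the tether outside the diene as the reaction requires, and no stereocentre arises at C3 or C4.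

**Step 9**
Reactants: 11 bis-silyl cycloadduct
Product: 13 7β-(tert-butyldimethylsilyloxy)-13,13-(ethylenedioxy)-14,15-dinorlabd-8(17)-en-3-one, via lithium enolate 12 (not isolated)
Conditions: MeLi, THF, 0 °C → rt; then DMPU, MeI, −78 → 0 °C
Reagents that add atoms: iodomethane, CI; methyllithium, [Li]C (its lithium is carried only in 12)
Why: Regiospecific enolate alkylation: MeLi cleaves the enol silyl ether to the C3–C4 lithium enolate without equilibration, MeI alkylates it on carbon at C4 to create the gem-dimethyl carbon (no stereocentre), and the alkyl silyl ether, the dioxolane and the alkene are inert to both reagents.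

**Step 10**
Reactants: 13 4,4-dimethyl 3-ketone
Product: 16 7β-hydroxy-14,15-dinorlabd-8(17)-en-13-one, via hydrazone 14 (not isolated), via ketal alcohol 15 (not isolated)
Conditions: N2H4·H2O, KOH, diethylene glycol, 130 then 200 °C; then 2 M HCl, THF, rt
Reagents that add atoms: hydrazine hydrate, NN.O (its nitrogen is carried only in 14); water, O (oxygen of the C13 carbonyl of 16)
Why: Wolff–Kishner reduction removes the temporary C3 carbonyl through its hydrazone with loss of N2, the hot hydroxide also cleaves the C7 silyl ether (any remainder falls in the acid stage), and the dilute acid then hydrolyses the dioxolane without ionising the allylic alcohol; isolated alkenes and the ketal survive the basic stage.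

**Step 11**
Reactants: 16 hydroxy methyl ketone
Product: 17 ethyl (13E)-7β-hydroxylabda-8(17),13-dien-15-oate
Conditions: (EtO)2P(O)CH2CO2Et, NaH (excess), THF, 0 → 50 °C
Reagents that add atoms: triethyl phosphonoacetate, CCOC(=O)CP(=O)(OCC)OCC
Why: Horner–Wadsworth–Emmons olefination of the methyl ketone should place the ester anti to the larger CH2 branch and so favour the 13E enoate (the minor 13Z isomer is removed by chromatography), and the phosphonate carbanion, used in excess, is not acylated by the hindered C7 alkoxide.

**Step 12**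
Reactants: 17 7β-hydroxy 8(17)-ene ester
Product: 19 ethyl (13E)-17-hydroxylabda-7,13-dien-15-oate, via trimethylsilyl ether 18 (not isolated)
Conditions: Ph3SiOReO3 (5 mol %), N,O-bis(trimethylsilyl)acetamide, Et2O, 0 °C → rt; then K2CO3, EtOH
Reagents that add atoms: N,O-bis(trimethylsilyl)acetamide, CC(=N[Si](C)(C)C)O[Si](C)(C)C (its silyl group is carried only in 18)
Why: Rhenium-oxo-catalysed 1,3-transposition of an allylic alcohol ([3,3] shift of the perrhenate ester) moves the oxygen from C7 to C17 and the double bond into ring B (C7=C8, geometry fixed by the ring), the equilibrium being drawn to the primary alcohol by its faster silylation; C9 and the enoate are not involved.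

**Step 13**
Reactants: 19 hydroxy ester
Product: 20 (13E)-labda-7,13-diene-15,17-diol
Conditions: i-Bu2AlH, CH2Cl2, −78 → 0 °C; aq. potassium sodium tartrate
Reagents that add atoms: none
Why: Hydride reduction of the conjugated ester with i-Bu2AlH gives the allylic alcohol by 1,2-addition only, with the 13E geometry and both trisubstituted alkenes untouched.

**Step 14**
Reactants: 20 diol
Product: 21 (13E)-labda-7,13-diene-15,17-diyl diacetate
Conditions: Ac2O, pyridine, DMAP (cat.), CH2Cl2, rt
Reagents that add atoms: acetic anhydride, CC(=O)OC(C)=O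
Why: Base-catalysed acylation (DMAP) of the two primary allylic alcohols gives the diacetate without allylic rearrangement.

**Compound list**
1 | (S)-(−)-limonene | CC1=CC[C@H](CC1)C(C)=C | starting material
2 | (3S)-6-oxo-3-(prop-1-en-2-yl)heptanal | O=CC[C@H](CCC(C)=O)C(C)=C | intermediate
3 | (3R)-2-methylidene-6-oxo-3-(prop-1-en-2-yl)heptanal | O=CC(=C)[C@H](CCC(C)=O)C(C)=C | intermediate
4 | methyl tiglate, methyl (2E)-2-methylbut-2-enoate | C/C=C(\C)C(=O)OC | starting material
5 | tert-butyl[(1-methoxy-2-methylbuta-1,3-dien-1-yl)oxy]dimethylsilane (acetal double-bond geometry not defined) | C=CC(C)=C(OC)O[Si](C)(C)C(C)(C)C | intermediate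
6 | methyl (2E,5S,7R)-5-hydroxy-2-methyl-6-methylidene-10-oxo-7-(prop-1-en-2-yl)undec-2-enoate | COC(=O)/C(C)=C/C[C@H](O)C(=C)[C@H](CCC(C)=O)C(C)=C | intermediate
7 | methyl (2E,5S,7R)-5-hydroxy-2-methyl-6-methylidene-9-(2-methyl-1,3-dioxolan-2-yl)-7-(prop-1-en-2-yl)non-2-enoate | COC(=O)/C(C)=C/C[C@H](O)C(=C)[C@H](CCC1(C)OCCO1)C(C)=C | intermediate
8 | (2E,5S,7R)-5-hydroxy-N-methoxy-N,2-dimethyl-6-methylidene-9-(2-methyl-1,3-dioxolan-2-yl)-7-(prop-1-en-2-yl)non-2-enamide | CON(C)C(=O)/C(C)=C/C[C@H](O)C(=C)[C@H](CCC1(C)OCCO1)C(C)=C | intermediate (not isolated)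
9 | (3E,6S,8R)-6-hydroxy-3-methyl-7-methylidene-10-(2-methyl-1,3-dioxolan-2-yl)-8-(prop-1-en-2-yl)dec-3-en-2-one | CC(=O)/C(C)=C/C[C@H](O)C(=C)[C@H](CCC1(C)OCCO1)C(C)=C | intermediate
10 | (3E,6S,8R)-2,6-bis(tert-butyldimethylsilyloxy)-3-methyl-7-methylidene-10-(2-methyl-1,3-dioxolan-2-yl)-8-(prop-1-en-2-yl)deca-1,3-diene | C=C(O[Si](C)(C)C(C)(C)C)/C(C)=C/C[C@H](O[Si](C)(C)C(C)(C)C)C(=C)[C@H](CCC1(C)OCCO1)C(C)=C | intermediate
11 | 3,7β-bis(tert-butyldimethylsilyloxy)-13,13-(ethylenedioxy)-14,15,18-trinorlabda-3,8(17)-diene | CC1(OCCO1)CC[C@H]2C(=C)[C@@H](O[Si](C)(C)C(C)(C)C)C[C@H]3C(C)=C(O[Si](C)(C)C(C)(C)C)CC[C@]23C | intermediate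
12 | lithium 7β-(tert-butyldimethylsilyloxy)-13,13-(ethylenedioxy)-14,15,18-trinorlabda-3,8(17)-dien-3-olate | CC1(OCCO1)CC[C@H]2C(=C)[C@@H](O[Si](C)(C)C(C)(C)C)C[C@H]3C(C)=C(O[Li])CC[C@]23C | intermediate (not isolated)
13 | 7β-(tert-butyldimethylsilyloxy)-13,13-(ethylenedioxy)-14,15-dinorlabd-8(17)-en-3-one | CC1(OCCO1)CC[C@H]2C(=C)[C@@H](O[Si](C)(C)C(C)(C)C)C[C@H]3C(C)(C)C(=O)CC[C@]23C | intermediate
14 | hydrazone of 13 at C3 (C=N geometry not defined) | CC1(OCCO1)CC[C@H]2C(=C)[C@@H](O[Si](C)(C)C(C)(C)C)C[C@H]3C(C)(C)C(=NN)CC[C@]23C | intermediate (not isolated)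
15 | 13,13-(ethylenedioxy)-14,15-dinorlabd-8(17)-en-7β-ol | CC1(OCCO1)CC[C@H]2C(=C)[C@@H](O)C[C@H]3C(C)(C)CCC[C@]23C | intermediate (not isolated)
16 | 7β-hydroxy-14,15-dinorlabd-8(17)-en-13-one | CC(=O)CC[C@H]1C(=C)[C@@H](O)C[C@H]2C(C)(C)CCC[C@]12C | intermediate
17 | ethyl (13E)-7β-hydroxylabda-8(17),13-dien-15-oate | CCOC(=O)/C=C(\C)CC[C@H]1C(=C)[C@@H](O)C[C@H]2C(C)(C)CCC[C@]12C | intermediate
18 | ethyl (13E)-17-(trimethylsilyloxy)labda-7,13-dien-15-oate | CCOC(=O)/C=C(\C)CC[C@H]1C(CO[Si](C)(C)C)=CC[C@H]2C(C)(C)CCC[C@]12C | intermediate (not isolated)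
19 | ethyl (13E)-17-hydroxylabda-7,13-dien-15-oate | CCOC(=O)/C=C(\C)CC[C@H]1C(CO)=CC[C@H]2C(C)(C)CCC[C@]12C | intermediate
20 | (13E)-labda-7,13-diene-15,17-diol | OC/C=C(\C)CC[C@H]1C(CO)=CC[C@H]2C(C)(C)CCC[C@]12C | intermediate
21 | (13E)-labda-7,13-diene-15,17-diyl diacetate (5S,9R,10S) | CC(=O)OC/C=C(\C)CC[C@H]1C(COC(C)=O)=CC[C@H]2C(C)(C)CCC[C@]12C | target

**Step count**
Total step count: 14. Longest linear sequence: 13 steps (steps 1, 2 and 4–14; step 3 prepares 5 from 4).

**Steps most likely to fail**

Step 8 (cycloaddition). The tether-exo (trans) and tether-endo (cis) modes may not be told apart well enough, or the unactivated cycloaddition may be so slow that the silyl dienol ether degrades at the temperature needed. The fallback sets out from 9 and comes back at 16; it activates the dienophile through another oxidation level. SeO2 (cat.)/t-BuOOH followed by TEMPO/PhI(OAc)2 should oxidise the isopropenyl methyl group of 9 (C20) to the 2-substituted acrolein F1. TBSOTf/Et3N then gives the siloxydiene aldehyde F2. The now polarity-matched intramolecular Diels–Alder reaction (toluene, 60–80 °C, or Me2AlCl at −78 °C; aldehyde endo, tether exo) should give the trans-fused angular aldehyde F3. Benzyltrimethylammonium fluoride/MeI converts its enol silyl ether into the 4,4-dimethyl keto aldehyde F4. The conditions of step 10 then reduce both carbonyl groups through the bis-hydrazone F5 to 15 and on to 16, so the extra carbonyl costs no removal step.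

Step 4 (vinylogous aldol). Conjugate addition to the 2-substituted acrolein, Lewis-acid-induced ene closure onto the isopropenyl group, or weak catalyst control at C7 may interfere. The fallback sets out from 3 and comes back at 10; it makes the C6–C7 bond by an auxiliary-controlled acetate aldol and the C4=C5 bond by a Wittig reaction. The titanium enolate of (R)-3-acetyl-4-isopropyl-1,3-thiazolidine-2-thione (TiCl4, i-Pr2NEt, CH2Cl2, −78 °C; auxiliary antipode chosen for 7β) adds to the aldehyde of 3 to give the aldol adduct F6. TBSOTf/2,6-lutidine gives the silyl ether F7. 1,2-Bis(trimethylsilyloxy)ethane with Me3SiOTf (cat.) at −78 °C gives the dioxolane F8. i-Bu2AlH at −78 °C cleaves the auxiliary to the aldehyde F9. 3-(Triphenylphosphoranylidene)butan-2-one gives the E-enone silyl ether F10, and the conditions of step 7 convert it into 10.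

Step 12 (1,3-transposition). The equilibrium may not be driven if silylation of the secondary C7 hydroxyl competes with that of the primary C17 hydroxyl, and dehydration to the C6=C7/C8=C17 diene may occur. The fallback sets out from 17 and comes back at 20; it uses irreversible allylic substitution with rearrangement. SOCl2 in Et2O (internal return with allylic shift) should convert 17 into the primary allylic chloride F11. KOAc/18-crown-6 in MeCN gives the allylic acetate F12. i-Bu2AlH then reduces both ester groups to give 20.

**Further compounds**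
F1 | step 8 | C20 aldehyde of 9 (2-substituted acrolein; C7 hydroxyl free) | CC(=O)/C(C)=C/C[C@H](O)C(=C)[C@H](CCC1(C)OCCO1)C(=C)C=O
F2 | step 8 | bis(tert-butyldimethylsilyl) siloxydiene of F1 (C20 aldehyde analogue of 10) | C=C(O[Si](C)(C)C(C)(C)C)/C(C)=C/C[C@H](O[Si](C)(C)C(C)(C)C)C(=C)[C@H](CCC1(C)OCCO1)C(=C)C=O
F3 | step 8 | trans-fused cycloadduct with angular C20 aldehyde (C20-oxo analogue of 11) | CC1(OCCO1)CC[C@H]2C(=C)[C@@H](O[Si](C)(C)C(C)(C)C)C[C@H]3C(C)=C(O[Si](C)(C)C(C)(C)C)CC[C@]23C=O
F4 | step 8 | 4,4-dimethyl 3-keto 20-aldehyde (C20-oxo analogue of 13) | CC1(OCCO1)CC[C@H]2C(=C)[C@@H](O[Si](C)(C)C(C)(C)C)C[C@H]3C(C)(C)C(=O)CC[C@]23C=O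
F5 | step 8 | bis-hydrazone of F4 (C=N geometries not defined) | CC1(OCCO1)CC[C@H]2C(=C)[C@@H](O[Si](C)(C)C(C)(C)C)C[C@H]3C(C)(C)C(=NN)CC[C@]23C=NN
F6 | step 4 | acetate aldol adduct of 3 with the (R)-4-isopropylthiazolidine-2-thione auxiliary | O=C(C[C@H](O)C(=C)[C@H](CCC(C)=O)C(C)=C)N1C(=S)SC[C@H]1C(C)C
F7 | step 4 | tert-butyldimethylsilyl ether of F6 | O=C(C[C@H](O[Si](C)(C)C(C)(C)C)C(=C)[C@H](CCC(C)=O)C(C)=C)N1C(=S)SC[C@H]1C(C)C
F8 | step 4 | dioxolane of F7 | O=C(C[C@H](O[Si](C)(C)C(C)(C)C)C(=C)[C@H](CCC2(C)OCCO2)C(C)=C)N1C(=S)SC[C@H]1C(C)C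
F9 | step 4 | β-silyloxy aldehyde (C5 aldehyde with C7 silyl ether and C13 dioxolane) | O=CC[C@H](O[Si](C)(C)C(C)(C)C)C(=C)[C@H](CCC1(C)OCCO1)C(C)=C
F10 | step 4 | C7 tert-butyldimethylsilyl ether of 9 | CC(=O)/C(C)=C/C[C@H](O[Si](C)(C)C(C)(C)C)C(=C)[C@H](CCC1(C)OCCO1)C(C)=C
F11 | step 12 | ethyl (13E)-17-chlorolabda-7,13-dien-15-oate | CCOC(=O)/C=C(\C)CC[C@H]1C(CCl)=CC[C@H]2C(C)(C)CCC[C@]12C
F12 | step 12 | ethyl (13E)-17-acetoxylabda-7,13-dien-15-oate | CCOC(=O)/C=C(\C)CC[C@H]1C(COC(C)=O)=CC[C@H]2C(C)(C)CCC[C@]12C
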